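The C ring pyranone is cut at C4a–C4 and C4–C3. Its carbonyl carbon C4 is bonded only to C4a of the fully substituted A ring and to C3, so it maps onto one molecule of CO placed between an aryl–palladium and an alkynyl group. One carbonylative Sonogashira coupling joins a MOM-protected ortho-iodophenol that already carries the four A-ring methoxy groups, CO and the B-ring arylacetylene into an open-chain alkynone. Both phenolic oxygens (O1 and the 3'-oxygen) travel as MOM ethers, so a single amine-then-acid operation afterwards forms O1–C2 and frees the 3'-hydroxyl.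

Key step: step 6

Assumption: the target has no stereogenic centre or axis, so it is one achiral compound and no step has to set configuration.

**Step 1**
Reactants: 1 1,2,3,4-tetramethoxybenzene
Product: 4 2,3,4,5-tetramethoxyphenol, via aryllithium 2 (not isolated), via lithium aryltrimethoxyborate 3 (not isolated)
Conditions: n-BuLi, TMEDA, THF, 0 °C; B(OMe)3, −78 °C → rt; AcOH, 30% aq. H2O2, 0 °C → rt
Reagents that add atoms: n-butyllithium, [Li]CCCC (lithium of 2 and 3 only); trimethyl borate, COB(OC)OC (boron and methoxy groups of 3 only); hydrogen peroxide, OO (the hydroxyl oxygen of 4)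
Why: Directed ortho-metalation can give only one aryllithium because the two ring hydrogens of 1 are equivalent and each lies next to a methoxy group, and borate trapping followed by peroxide-induced 1,2-aryl shift (boronate oxidation) should deliver the phenol.

**Step 2**
Reactants: 4 2,3,4,5-tetramethoxyphenol
Product: 5 1-(methoxymethoxy)-2,3,4,5-tetramethoxybenzene
Conditions: NaH, MOMCl, THF, 0 °C → rt
Reagents that add atoms: chloromethyl methyl ether, COCCl
Why: O-Alkylation of the sodium phenoxide with the reactive α-chloro ether (Williamson-type MOM protection) should be fast and clean.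

**Step 3**
Reactants: 5 1-(methoxymethoxy)-2,3,4,5-tetramethoxybenzene
Product: 7 1-iodo-2-(methoxymethoxy)-3,4,5,6-tetramethoxybenzene, via ortho-lithiated MOM ether 6 (not isolated)
Conditions: n-BuLi, THF, −78 → 0 °C; I2, THF, −78 °C → rt
Reagents that add atoms: n-butyllithium, [Li]CCCC (lithium of 6 only); iodine, II
Why: Directed ortho-metalation at the single remaining ring hydrogen, which is flanked by OMOM and OMe, followed by iodinolysis of the aryllithium should place iodine without any oxidant touching a free electron-rich phenol.

**Step 4**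
Reactants: 8 3-hydroxy-4,5-dimethoxybenzaldehyde
Product: 9 3,4-dimethoxy-5-(methoxymethoxy)benzaldehyde
Conditions: MOMCl, i-Pr2NEt, CH2Cl2, 0 °C → rt
Reagents that add atoms: chloromethyl methyl ether, COCCl
Why: Amine-mediated MOM protection of the phenol is a standard O-alkylation that leaves the non-enolisable aldehyde untouched.

**Step 5**
Reactants: 9 3,4-dimethoxy-5-(methoxymethoxy)benzaldehyde
Product: 10 5-ethynyl-1,2-dimethoxy-3-(methoxymethoxy)benzene
Conditions: dimethyl (1-diazo-2-oxopropyl)phosphonate, K2CO3, MeOH, 0 °C → rt
Reagents that add atoms: dimethyl (1-diazo-2-oxopropyl)phosphonate, CC(=O)C(=[N+]=[N-])P(=O)(OC)OC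
Why: Seyferth–Gilbert homologation in its Ohira–Bestmann form should convert the aryl aldehyde into the terminal alkyne in one operation under mild base that the MOM ether tolerates.

**Step 6**
Reactants: 7 1-iodo-2-(methoxymethoxy)-3,4,5,6-tetramethoxybenzene; 11 carbon monoxide; 10 5-ethynyl-1,2-dimethoxy-3-(methoxymethoxy)benzene
Product: 12 3-[3,4-dimethoxy-5-(methoxymethoxy)phenyl]-1-[2-(methoxymethoxy)-3,4,5,6-tetramethoxyphenyl]prop-2-yn-1-one
Conditions: PdCl2(PPh3)2 (5 mol %), Et3N, THF, CO (10 bar), 50 °C, copper-free, slow addition of 10
Reagents that add atoms: none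
Why: Oxidative addition of the C–I bond of 7 to Pd(0), CO coordination and migratory insertion to an aroyl–palladium(II) iodide, amine-assisted transfer of the acetylide of 10 and reductive elimination should form C4a–C4 and C4–C3 in one catalytic cycle. The closest known reaction type is the three-component carbonylative Sonogashira coupling of ortho-alkoxy aryl iodides with CO and terminal alkynes to aryl alkynyl ketones. No ring is closed and no stereocentre is created; the MOM ether on the ortho oxygen keeps the product acyclic and stops the phenol from capturing the acyl–palladium or cyclising in 5-exo mode. The selectivity needed is CO insertion ahead of alkynyl transfer, which CO pressure, the absence of copper (slow acetylide transfer) and the di-ortho-oxygenated, electron-rich aryl–palladium (fast CO insertion, hindered direct alkynylation) should secure. Iodine occupies the one A-ring position that was free, so the substitution pattern is settled before the coupling, and the tertiary amine base cannot add to the ynone.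

**Step 7**
Reactants: 12 3-[3,4-dimethoxy-5-(methoxymethoxy)phenyl]-1-[2-(methoxymethoxy)-3,4,5,6-tetramethoxyphenyl]prop-2-yn-1-one
Product: 14 3'-hydroxy-5,6,7,8,4',5'-hexamethoxyflavone, via diethylamino enaminone 13 (not isolated)
Conditions: Et2NH, EtOH, 40 °C; concentrate; HCl (3 M in MeOH), 50 °C
Reagents that add atoms: diethylamine, CCNCC (nitrogen and ethyl groups of 13 only; nothing remains in 14)
Why: Aza-Michael addition of diethylamine to the ynone while both phenols are masked should give the β-enaminone, and methanolic HCl then cleaves both MOM acetals and lets the freed C8a hydroxyl attack the protonated vinylogous amide at C2 with loss of diethylamine (addition–elimination chromone closure), which can only give the six-membered pyranone because C3 of an enaminone is not electrophilic; the aryl methyl ethers should survive dilute methanolic HCl at this temperature.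

**Compound list**
1 | 1,2,3,4-tetramethoxybenzene | COc1ccc(OC)c(OC)c1OC | starting material
2 | (2,3,4,5-tetramethoxyphenyl)lithium | [Li]c1cc(OC)c(OC)c(OC)c1OC | intermediate
3 | lithium trimethoxy(2,3,4,5-tetramethoxyphenyl)borate | [Li+].CO[B-](OC)(OC)c1cc(OC)c(OC)c(OC)c1OC | intermediate
4 | 2,3,4,5-tetramethoxyphenol | Oc1cc(OC)c(OC)c(OC)c1OC | intermediate
5 | 1-(methoxymethoxy)-2,3,4,5-tetramethoxybenzene | COCOc1cc(OC)c(OC)c(OC)c1OC | intermediate
6 | [2-(methoxymethoxy)-3,4,5,6-tetramethoxyphenyl]lithium | COCOc1c([Li])c(OC)c(OC)c(OC)c1OC | intermediate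
7 | 1-iodo-2-(methoxymethoxy)-3,4,5,6-tetramethoxybenzene | COCOc1c(I)c(OC)c(OC)c(OC)c1OC | intermediate
8 | 3-hydroxy-4,5-dimethoxybenzaldehyde | COc1cc(C=O)cc(O)c1OC | starting material
9 | 3,4-dimethoxy-5-(methoxymethoxy)benzaldehyde | COCOc1cc(C=O)cc(OC)c1OC | intermediate
10 | 5-ethynyl-1,2-dimethoxy-3-(methoxymethoxy)benzene | COCOc1cc(C#C)cc(OC)c1OC | intermediate
11 | carbon monoxide | [C-]#[O+] | starting material
12 | 3-[3,4-dimethoxy-5-(methoxymethoxy)phenyl]-1-[2-(methoxymethoxy)-3,4,5,6-tetramethoxyphenyl]prop-2-yn-1-one | COCOc1c(C(=O)C#Cc2cc(OC)c(OC)c(OCOC)c2)c(OC)c(OC)c(OC)c1OC | intermediate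
13 | 3-(diethylamino)-3-[3,4-dimethoxy-5-(methoxymethoxy)phenyl]-1-[2-(methoxymethoxy)-3,4,5,6-tetramethoxyphenyl]prop-2-en-1-one (C=C geometry not controlled and not needed; it is lost on ring closure) | CCN(CC)C(=CC(=O)c1c(OCOC)c(OC)c(OC)c(OC)c1OC)c1cc(OC)c(OC)c(OCOC)c1 | intermediate
14 | 3'-hydroxy-5,6,7,8,4',5'-hexamethoxyflavone (achiral) | COc1cc(-c2cc(=O)c3c(OC)c(OC)c(OC)c(OC)c3o2)cc(O)c1OC | target

**Totals**
Total step count: 7. Longest linear sequence: 5 steps (steps 1, 2, 3, 6, 7); steps 4 and 5 form the second branch.

**Steps most likely to fail**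

Step 6. Oxidative addition of the electron-rich, doubly ortho-substituted iodide may be slow under CO, alkynyl transfer may overtake CO insertion and give the diarylalkyne, or the alkyne may be lost to oligomerisation. The fallback avoids CO and palladium and sets out from MOM ether 5 and alkyne 10. Compound 5 is lithiated as in step 3 (aryllithium 6) and quenched with DMF to give 2-(methoxymethoxy)-3,4,5,6-tetramethoxybenzaldehyde F1. Alkyne 10 is deprotonated with n-BuLi in THF at −78 °C to {[3,4-dimethoxy-5-(methoxymethoxy)phenyl]ethynyl}lithium F2. Addition of F2 to F1, with NH4Cl work-up, should give racemic 3-[3,4-dimethoxy-5-(methoxymethoxy)phenyl]-1-[2-(methoxymethoxy)-3,4,5,6-tetramethoxyphenyl]prop-2-yn-1-ol F3. Oxidation of this propargylic alcohol with activated MnO2 in CH2Cl2 removes the stereocentre and returns to the route at ynone 12.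

Step 7. Amine addition to the electron-rich β-aryl ynone may stall, the enaminone may hydrolyse before closing, only one acetal may be cleaved, or forcing acid may begin to cleave the C5 methyl ether. The fallback sets out from 12 and separates deprotection from ring closure. Methanolic HCl at room temperature removes both MOM groups to give 3-(3-hydroxy-4,5-dimethoxyphenyl)-1-(2-hydroxy-3,4,5,6-tetramethoxyphenyl)prop-2-yn-1-one F4. Catalytic DMAP in DMF then closes the ring by 6-endo oxa-Michael addition through nucleophilic catalysis, returning at target 14. Any flavone already formed in the acid stage is the desired product.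

Step 1. Metalation may be incomplete, or the very electron-rich phenol may be over-oxidised towards a methoxybenzoquinone in the peroxide stage. The fallback sets out from 1 and uses electrophilic substitution in place of metalation. Vilsmeier–Haack formylation (POCl3, DMF) should give 2,3,4,5-tetramethoxybenzaldehyde F5. Baeyer–Villiger (Dakin-type) oxidation with mCPBA in CH2Cl2 gives 2,3,4,5-tetramethoxyphenyl formate F6. Hydrolysis with aqueous KOH in MeOH returns to the route at phenol 4.

**Further compounds**
F1 | step 6 | 2-(methoxymethoxy)-3,4,5,6-tetramethoxybenzaldehyde | COCOc1c(C=O)c(OC)c(OC)c(OC)c1OC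
F2 | step 6 | {[3,4-dimethoxy-5-(methoxymethoxy)phenyl]ethynyl}lithium | [Li]C#Cc1cc(OC)c(OC)c(OCOC)c1
F3 | step 6 | 3-[3,4-dimethoxy-5-(methoxymethoxy)phenyl]-1-[2-(methoxymethoxy)-3,4,5,6-tetramethoxyphenyl]prop-2-yn-1-ol (racemic) | COCOc1c(C(O)C#Cc2cc(OC)c(OC)c(OCOC)c2)c(OC)c(OC)c(OC)c1OC
F4 | step 7 | 3-(3-hydroxy-4,5-dimethoxyphenyl)-1-(2-hydroxy-3,4,5,6-tetramethoxyphenyl)prop-2-yn-1-one | COc1cc(C#CC(=O)c2c(O)c(OC)c(OC)c(OC)c2OC)cc(O)c1OC
F5 | step 1 | 2,3,4,5-tetramethoxybenzaldehyde | COc1cc(C=O)c(OC)c(OC)c1OC
F6 | step 1 | 2,3,4,5-tetramethoxyphenyl formate | COc1cc(OC=O)c(OC)c(OC)c1OC
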